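**Retrosynthetic overview**

1. Target numbering (benzofuran): O1, C2 (aryl), C3 (methyl), C3a (allyl), C4=C5(OMe), C6(=O), C7, C7a; ring A is the tetrahydrofuran, ring B the cyclohexenone.
2. Ring B is cut last at C4=C5 (intramolecular aldol condensation of keto aldehyde 16). The C4 aldehyde and the C3a allyl group go back to the two ester groups of tetrahydrofuran-3,3-diester 10: one ester is excised and replaced by allyl through the enolate, the other is reduced.
3. Ring A of 10 is cut at O1–C2 and C3a–C7a in one operation: formal [3+2] cycloaddition of donor–acceptor cyclopropane 3 (C2–C3–C3a) with the carbonyl group of aldehyde 9 (C7a=O1). Rings form in the order cyclopropane, ring A, ring B.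
4. Enabling feature: in ring A the benzylic C2 carries the electron-rich 3,4-dimethoxyphenyl group (cation-stabilising) and stands 1,3 to the quaternary C3a, whose two carbon substituents (allyl, C4) can both come from esters (carbanion-stabilising), while O1–C7a is a masked C=O. This is the retron of a 2-aryl-cyclopropane-1,1-diester plus an aldehyde.
5. 3 comes from (E)-methylisoeugenol and dimethyl diazomalonate (asymmetric cyclopropanation); 9 comes from (S)-glycidyl methyl ether, whose stereocentre (future C6) is temporary and is erased by oxidation in step 8.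

Key step: step 4

Assumption: the sense of induction of Rh2(S-NTTL)4 (dirhodium tetrakis[N-(1,8-naphthaloyl)-(S)-tert-leucinate]) with this (E)-1-arylpropene is taken to give (2R,3S)-3; if it proves opposite, the (R)-configured catalyst is used and nothing else changes.

**Step 1**
Reactants: 1 (E)-methylisoeugenol [(E)-1,2-dimethoxy-4-(prop-1-en-1-yl)benzene]; 2 dimethyl diazomalonate
Product: 3 dimethyl (2R,3S)-2-(3,4-dimethoxyphenyl)-3-methylcyclopropane-1,1-dicarboxylate
Conditions: Rh2(S-NTTL)4 (1 mol %), CH2Cl2, 40 °C, 2 (1.3 equiv) added over 6 h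
Reagents that add atoms: none
Why: Rhodium-carbene cyclopropanation: the electrophilic bis(methoxycarbonyl)carbene adds in a concerted and stereospecific way to the electron-rich (E)-alkene, so aryl and methyl stay trans, and the chiral carboxylate pocket of the dirhodium catalyst should select the alkene face that leads to the (2R,3S) enantiomer.

**Step 2**
Reactants: 4 (S)-glycidyl methyl ether [(2S)-2-(methoxymethyl)oxirane]; 5 vinylmagnesium bromide
Product: 7 (2S)-1-methoxypent-4-en-2-yl pivalate, via bromomagnesium (2S)-1-methoxypent-4-en-2-olate 6 (not isolated)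
Conditions: 5 (1.2 equiv), CuI (10 mol %), THF, −40 to 0 °C; then pivaloyl chloride (1.5 equiv), DMAP (5 mol %), 0 °C to rt
Reagents that add atoms: pivaloyl chloride, CC(C)(C)C(Cl)=O
Why: Copper-catalysed Grignard opening of the epoxide at its unsubstituted carbon (SN2, the stereocentre is not involved) and acylation of the resulting magnesium alkoxide in the same flask; the pivalate has no α-hydrogen and a hindered carbonyl, which protects it in steps 4 to 6.

**Step 3**
Reactants: 7 (2S)-1-methoxypent-4-en-2-yl pivalate
Product: 9 (2S)-1-methoxy-4-oxobutan-2-yl pivalate, via ozonide 8 (not isolated)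
Conditions: O3, CH2Cl2, −78 °C; then PPh3, −78 °C to rt
Reagents that add atoms: ozone, [O-][O+]=O
Why: Ozonolysis with reductive work-up cleaves the only C=C bond to the aldehyde under neutral conditions, so the β-acyloxy aldehyde is not exposed to base and the stereocentre is untouched.

**Step 4**
Reactants: 3 dimethyl (2R,3S)-2-(3,4-dimethoxyphenyl)-3-methylcyclopropane-1,1-dicarboxylate; 9 (2S)-1-methoxy-4-oxobutan-2-yl pivalate
Product: 10 dimethyl (2S,4R,5S)-5-(3,4-dimethoxyphenyl)-2-[(2S)-3-methoxy-2-(pivaloyloxy)propyl]-4-methyloxolane-3,3-dicarboxylate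
Conditions: Sn(OTf)2 (10 mol %), 9 (1.5 equiv), 4 Å molecular sieves, CH2Cl2, −30 to 0 °C
Reagents that add atoms: none
Why: Formal [3+2] cycloaddition of a donor–acceptor cyclopropane with an aldehyde, the closest known type being the Lewis-acid-catalysed cycloaddition of 2-aryl-cyclopropane-1,1-diesters (2,3-disubstituted ones with dialkoxyphenyl donors included) with aldehydes: Sn(OTf)2 chelates the geminal diester of 3, the carbonyl oxygen of 9 attacks the benzylic carbon in an SN2-like way within a tight ion pair (O1–C2), and the malonate carbon then adds to the oxocarbenium carbon (C3a–C7a). Ring A closes by this C–C bond formation, a five-membered aldol-type closure that is formally 5-(enolexo)-endo-trig and is routine for oxocarbenium acceptors in this reaction class; no other ring is formed. C2 is set by inversion at the benzylic cyclopropane carbon, so the trans-cyclopropane should give the 2,3-cis (aryl/methyl) tetrahydrofuran; C7a is set in the ring closure, where the (E)-oxocarbenium ion and an envelope transition state with the side chain pseudo-equatorial should place aryl and side chain cis; C3 is carried over and C3a is not yet stereogenic. Attack at C2 and not at the methyl-bearing C3 follows from benzylic stabilisation of the developing positive charge, and the aldehyde oxygen is the only good nucleophile present, since pivalate and ether oxygens are much weaker. The selectivity that the step needs is SN2 over SN1 at the very electron-rich benzylic carbon, which the chelating diester, the mild catalyst and the low temperature should secure; the carbonyl partner must be intermolecular, because only then can its oxygen reach the rear side of the C2–C3a bond.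

**Step 5**
Reactants: 10 dimethyl (2S,4R,5S)-5-(3,4-dimethoxyphenyl)-2-[(2S)-3-methoxy-2-(pivaloyloxy)propyl]-4-methyloxolane-3,3-dicarboxylate
Product: 11 methyl (2S,4R,5S)-5-(3,4-dimethoxyphenyl)-2-[(2S)-3-methoxy-2-(pivaloyloxy)propyl]-4-methyloxolane-3-carboxylate (both C3 epimers)
Conditions: LiCl (3 equiv), H2O (2 equiv), DMSO, 150 °C
Reagents that add atoms: none
Why: Krapcho dealkoxycarbonylation: chloride demethylates one ester by SN2, the carboxylate loses CO2 and the carbanion is protonated by water; the configuration of the new C–H carbon is irrelevant because it becomes an enolate carbon in step 6, and the neutral medium should leave the benzylic ether and the pivalate intact.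

**Step 6**
Reactants: 11 methyl (2S,4R,5S)-5-(3,4-dimethoxyphenyl)-2-[(2S)-3-methoxy-2-(pivaloyloxy)propyl]-4-methyloxolane-3-carboxylate; 12 allyl bromide
Product: 14 methyl (2S,3S,4R,5S)-5-(3,4-dimethoxyphenyl)-2-[(2S)-3-methoxy-2-(pivaloyloxy)propyl]-4-methyl-3-(prop-2-en-1-yl)oxolane-3-carboxylate, via lithium enolate 13 (not isolated)
Conditions: LiN(iPr)2 (LDA, commercial solution, 1.5 equiv), THF, −78 to −40 °C; then 12 (3 equiv), DMPU, −78 to 0 °C
Reagents that add atoms: none
Why: Ester enolate C-alkylation: the exocyclic enolate at C3a has one face blocked by the cis-disposed aryl, methyl and side-chain groups on C2, C3 and C7a, so allyl bromide should enter from the open face and fix the quaternary C3a with allyl trans to the methyl group and the ester cis to the side chain; ring opening of this β-alkoxy enolate would be a retro-5-endo-trig process and should be slow at low temperature.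

**Step 7**
Reactants: 14 methyl (2S,3S,4R,5S)-5-(3,4-dimethoxyphenyl)-2-[(2S)-3-methoxy-2-(pivaloyloxy)propyl]-4-methyl-3-(prop-2-en-1-yl)oxolane-3-carboxylate
Product: 15 (2S)-1-[(2S,3R,4R,5S)-5-(3,4-dimethoxyphenyl)-3-(hydroxymethyl)-4-methyl-3-(prop-2-en-1-yl)oxolan-2-yl]-3-methoxypropan-2-ol
Conditions: LiAlH4 (3 equiv), THF, 0 °C to rt; aqueous NaOH work-up
Reagents that add atoms: none
Why: Hydride reduction with LiAlH4: the methyl ester is reduced to the primary alcohol (future C4) and the pivalate is cleaved to the secondary alcohol (future C6) in one operation, with no stereocentre affected.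

**Step 8**
Reactants: 15 (2S)-1-[(2S,3R,4R,5S)-5-(3,4-dimethoxyphenyl)-3-(hydroxymethyl)-4-methyl-3-(prop-2-en-1-yl)oxolan-2-yl]-3-methoxypropan-2-ol
Product: 16 (2S,3S,4R,5S)-5-(3,4-dimethoxyphenyl)-2-(3-methoxy-2-oxopropyl)-4-methyl-3-(prop-2-en-1-yl)oxolane-3-carbaldehyde
Conditions: (COCl)2 (4 equiv), DMSO (8 equiv), CH2Cl2, −78 °C; then Et3N (12 equiv), −78 to 0 °C
Reagents that add atoms: none
Why: Swern oxidation: both hydroxyl groups are converted into alkoxysulfonium ions before the base is added, so the new aldehyde never meets a free hydroxyl group (no lactol or lactone), and the temporary stereocentre at C6 is erased on formation of the ketone.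

**Step 9**
Reactants: 16 (2S,3S,4R,5S)-5-(3,4-dimethoxyphenyl)-2-(3-methoxy-2-oxopropyl)-4-methyl-3-(prop-2-en-1-yl)oxolane-3-carbaldehyde
Product: 18 (2S,3R,3aR,7aS)-2-(3,4-dimethoxyphenyl)-5-methoxy-3-methyl-3a-(prop-2-en-1-yl)-3,3a,7,7a-tetrahydro-1-benzofuran-6(2H)-one, via aldol adduct 17 (not isolated)
Conditions: KOH (0.2 equiv), MeOH, 0 °C to rt
Reagents that add atoms: none
Why: Intramolecular aldol condensation, 6-(enolendo)-exo-trig: of the two enolisable positions only the methoxy-bearing C5 can reach the non-enolisable C4 aldehyde in a six-membered ring, E1cB dehydration of aldol 17 gives the 2-methoxy enone, and the cis ring fusion follows from the cis arrangement of aldehyde and side chain set in steps 4 and 6; a reversible retro-oxa-Michael opening at C7a can only close again to the same cis-fused ring system.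

**Compound list**

1 | (E)-methylisoeugenol, (E)-1,2-dimethoxy-4-(prop-1-en-1-yl)benzene | COc1ccc(/C=C/C)cc1OC | starting material
2 | dimethyl diazomalonate | COC(=O)C(=[N+]=[N-])C(=O)OC | starting material
3 | dimethyl (2R,3S)-2-(3,4-dimethoxyphenyl)-3-methylcyclopropane-1,1-dicarboxylate | COc1ccc(cc1OC)[C@H]1[C@H](C)C1(C(=O)OC)C(=O)OC | intermediate
4 | (S)-glycidyl methyl ether, (2S)-2-(methoxymethyl)oxirane | COC[C@@H]1CO1 | starting material
5 | vinylmagnesium bromide | C=C[Mg]Br | starting material
6 | bromomagnesium (2S)-1-methoxypent-4-en-2-olate (not isolated) | COC[C@@H](O[Mg]Br)CC=C | intermediate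
7 | (2S)-1-methoxypent-4-en-2-yl pivalate | COC[C@@H](OC(=O)C(C)(C)C)CC=C | intermediate
8 | ozonide of 7, (2S)-1-methoxy-3-(1,2,4-trioxolan-3-yl)propan-2-yl pivalate (not isolated) | COC[C@@H](OC(=O)C(C)(C)C)CC1OCOO1 | intermediate
9 | (2S)-1-methoxy-4-oxobutan-2-yl pivalate | COC[C@@H](OC(=O)C(C)(C)C)CC=O | intermediate
10 | dimethyl (2S,4R,5S)-5-(3,4-dimethoxyphenyl)-2-[(2S)-3-methoxy-2-(pivaloyloxy)propyl]-4-methyloxolane-3,3-dicarboxylate | COC(=O)C1(C(=O)OC)[C@H](C[C@H](OC(=O)C(C)(C)C)COC)O[C@H](c2ccc(OC)c(OC)c2)[C@@H]1C | intermediate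
11 | methyl (2S,4R,5S)-5-(3,4-dimethoxyphenyl)-2-[(2S)-3-methoxy-2-(pivaloyloxy)propyl]-4-methyloxolane-3-carboxylate (both C3 epimers) | COC(=O)C1[C@H](C[C@H](OC(=O)C(C)(C)C)COC)O[C@H](c2ccc(OC)c(OC)c2)[C@@H]1C | intermediate
12 | allyl bromide | C=CCBr | starting material
13 | lithium enolate of 11 (not isolated) | COC(O[Li])=C1[C@H](C[C@H](OC(=O)C(C)(C)C)COC)O[C@H](c2ccc(OC)c(OC)c2)[C@@H]1C | intermediate
14 | methyl (2S,3S,4R,5S)-5-(3,4-dimethoxyphenyl)-2-[(2S)-3-methoxy-2-(pivaloyloxy)propyl]-4-methyl-3-(prop-2-en-1-yl)oxolane-3-carboxylate | C=CC[C@@]1(C(=O)OC)[C@H](C[C@H](OC(=O)C(C)(C)C)COC)O[C@H](c2ccc(OC)c(OC)c2)[C@@H]1C | intermediate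
15 | (2S)-1-[(2S,3R,4R,5S)-5-(3,4-dimethoxyphenyl)-3-(hydroxymethyl)-4-methyl-3-(prop-2-en-1-yl)oxolan-2-yl]-3-methoxypropan-2-ol | C=CC[C@@]1(CO)[C@H](C[C@H](O)COC)O[C@H](c2ccc(OC)c(OC)c2)[C@@H]1C | intermediate
16 | (2S,3S,4R,5S)-5-(3,4-dimethoxyphenyl)-2-(3-methoxy-2-oxopropyl)-4-methyl-3-(prop-2-en-1-yl)oxolane-3-carbaldehyde | C=CC[C@@]1(C=O)[C@H](CC(=O)COC)O[C@H](c2ccc(OC)c(OC)c2)[C@@H]1C | intermediate
17 | aldol adduct, 4-hydroxy-4,5-dihydro derivative of 18 with the ring-fusion configuration of 18, mixture at C4 and C5 (not isolated) | C=CC[C@@]12C(O)C(OC)C(=O)C[C@@H]1O[C@H](c1ccc(OC)c(OC)c1)[C@@H]2C | intermediate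
18 | (2S,3R,3aR,7aS)-2-(3,4-dimethoxyphenyl)-5-methoxy-3-methyl-3a-(prop-2-en-1-yl)-3,3a,7,7a-tetrahydro-1-benzofuran-6(2H)-one | C=CC[C@@]12C=C(OC)C(=O)C[C@@H]1O[C@H](c1ccc(OC)c(OC)c1)[C@@H]2C | target

**Step count and risks**

Total step count: 9. Longest linear sequence: 8 steps (steps 2 to 9, from 4 to 18); the cyclopropane branch needs 7 (step 1, then steps 4 to 9).

Steps most likely to fail:

Step 4. What may go wrong is ionisation at the very electron-rich benzylic carbon, either in the cyclopropane before the SN2 event or at the benzylic C–O bond of the product afterwards. This would erode the inversion at C2 and lead to the 2,3-trans series. β-Elimination of pivalic acid from the aldehyde under the Lewis acid is a second concern. The fallback tempers the donor and postpones the methyl ether. It sets out from diazo ester 2 and aldehyde 9 and uses commercial (E)-2-methoxy-4-(prop-1-en-1-yl)phenyl acetate F1 in place of 1. Cyclopropanation of F1 with 2 under the conditions of step 1 should give dimethyl (2R,3S)-2-(4-acetoxy-3-methoxyphenyl)-3-methylcyclopropane-1,1-dicarboxylate F2, whose donor is comparable to phenyl, the donor class for which this cycloaddition transfers configuration most cleanly. Cycloaddition of F2 with 9 (Sn(OTf)2, CH2Cl2, rt) should give dimethyl (2S,4R,5S)-5-(4-acetoxy-3-methoxyphenyl)-2-[(2S)-3-methoxy-2-(pivaloyloxy)propyl]-4-methyloxolane-3,3-dicarboxylate F3. Mild methanolysis of the aryl acetate (K2CO3, MeOH, 0 °C; the alkyl pivalate and the methyl esters should remain) should give dimethyl (2S,4R,5S)-5-(4-hydroxy-3-methoxyphenyl)-2-[(2S)-3-methoxy-2-(pivaloyloxy)propyl]-4-methyloxolane-3,3-dicarboxylate F4. O-Methylation (MeI, K2CO3, acetone, rt) comes back to the route at 10.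

Step 1. What may go wrong is insufficient enantioface discrimination by the chiral dirhodium catalyst for a trans-1,2-disubstituted alkene with a malonate carbene. The fallback replaces catalyst control by resolution through the enantiopure aldehyde. It sets out from 1 and 2, which with the achiral catalyst Rh2(esp)2 (dirhodium bis(α,α,α′,α′-tetramethyl-1,3-benzenedipropanoate)) in CH2Cl2 should give the racemic trans-cyclopropane, that is 3 together with dimethyl (2S,3R)-2-(3,4-dimethoxyphenyl)-3-methylcyclopropane-1,1-dicarboxylate F5. Step 4 with enantiopure 9 should then give 10 and its diastereomer dimethyl (2R,4S,5R)-5-(3,4-dimethoxyphenyl)-2-[(2S)-3-methoxy-2-(pivaloyloxy)propyl]-4-methyloxolane-3,3-dicarboxylate F6, which differ in the relation of the ring to the temporary stereocentre of the side chain and are to be separated by chromatography or crystallisation. The fallback comes back to the route at 10.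

Step 5 (together with step 6). What may go wrong is incomplete dealkoxycarbonylation of the hindered geminal diester, thermal epimerisation at the benzylic ether at 150 °C, and afterwards sluggish deprotonation of the shielded C–H bond in step 6. The fallback replaces both steps by a radical decarboxylative allylation. It sets out from 10. Mono-saponification (LiOH, 1.1 equiv, THF/H2O, rt) should give the half ester (2S,4R,5S)-5-(3,4-dimethoxyphenyl)-3-(methoxycarbonyl)-2-[(2S)-3-methoxy-2-(pivaloyloxy)propyl]-4-methyloxolane-3-carboxylic acid F7 (either C3 epimer serves). Coupling with N-hydroxyphthalimide (N,N'-diisopropylcarbodiimide, DMAP cat., CH2Cl2) should give the redox-active 1,3-dioxoisoindolin-2-yl ester F8. Photoreductive decarboxylation in the presence of allyl phenyl sulfone (Ru(bpy)3(PF6)2 1 mol %, Hantzsch ester, iPr2NEt, CH2Cl2, blue LEDs, rt) should generate the planar tertiary radical at C3a, which is allylated on the face away from the three cis substituents. The fallback comes back to the route at 14.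

**Further compounds**

F1 | step 4 | (E)-2-methoxy-4-(prop-1-en-1-yl)phenyl acetate (isoeugenyl acetate) | CC(=O)Oc1ccc(/C=C/C)cc1OC
F2 | step 4 | dimethyl (2R,3S)-2-(4-acetoxy-3-methoxyphenyl)-3-methylcyclopropane-1,1-dicarboxylate | CC(=O)Oc1ccc(cc1OC)[C@H]1[C@H](C)C1(C(=O)OC)C(=O)OC
F3 | step 4 | dimethyl (2S,4R,5S)-5-(4-acetoxy-3-methoxyphenyl)-2-[(2S)-3-methoxy-2-(pivaloyloxy)propyl]-4-methyloxolane-3,3-dicarboxylate | COC(=O)C1(C(=O)OC)[C@H](C[C@H](OC(=O)C(C)(C)C)COC)O[C@H](c2ccc(OC(C)=O)c(OC)c2)[C@@H]1C
F4 | step 4 | dimethyl (2S,4R,5S)-5-(4-hydroxy-3-methoxyphenyl)-2-[(2S)-3-methoxy-2-(pivaloyloxy)propyl]-4-methyloxolane-3,3-dicarboxylate | COC(=O)C1(C(=O)OC)[C@H](C[C@H](OC(=O)C(C)(C)C)COC)O[C@H](c2ccc(O)c(OC)c2)[C@@H]1C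
F5 | step 1 | dimethyl (2S,3R)-2-(3,4-dimethoxyphenyl)-3-methylcyclopropane-1,1-dicarboxylate | COc1ccc(cc1OC)[C@@H]1[C@@H](C)C1(C(=O)OC)C(=O)OC
F6 | step 1 | dimethyl (2R,4S,5R)-5-(3,4-dimethoxyphenyl)-2-[(2S)-3-methoxy-2-(pivaloyloxy)propyl]-4-methyloxolane-3,3-dicarboxylate | COC(=O)C1(C(=O)OC)[C@@H](C[C@H](OC(=O)C(C)(C)C)COC)O[C@@H](c2ccc(OC)c(OC)c2)[C@H]1C
F7 | step 5 | (2S,4R,5S)-5-(3,4-dimethoxyphenyl)-3-(methoxycarbonyl)-2-[(2S)-3-methoxy-2-(pivaloyloxy)propyl]-4-methyloxolane-3-carboxylic acid | OC(=O)C1(C(=O)OC)[C@H](C[C@H](OC(=O)C(C)(C)C)COC)O[C@H](c2ccc(OC)c(OC)c2)[C@@H]1C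
F8 | step 5 | 3-(1,3-dioxoisoindolin-2-yl) 3-methyl (2S,4R,5S)-5-(3,4-dimethoxyphenyl)-2-[(2S)-3-methoxy-2-(pivaloyloxy)propyl]-4-methyloxolane-3,3-dicarboxylate | COC(=O)C1(C(=O)ON2C(=O)c3ccccc3C2=O)[C@H](C[C@H](OC(=O)C(C)(C)C)COC)O[C@H](c2ccc(OC)c(OC)c2)[C@@H]1C
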